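**Retrosynthetic overview**
1. Caespitol (14) ⇐ 1,2-halogen interchange of its trans-diaxial 3'-Cl/4'-Br isomer 13 ⇐ selenium-relayed anti chlorobromination of cyclohexene 12.
2. Bromo-oxane ring of 12 ⇐ electrochemical (anodic) 6-endo bromoetherification of hydroxy acetate 10, forming O1–C6 and C5–Br.
3. C3 carbinol of 10 ⇐ Felkin–Anh reduction of α-hydroxy ketone 9; C2 ⇐ chelation-controlled MeMgBr addition to ketol 7.
4. Cyclohexene ring of 7 ⇐ Diels–Alder of isoprene with α'-hydroxy enone 5 ⇐ methyl (S)-glycidate (1) + isobutenyl Grignard (2) + vinyl Grignard (4).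
5. Ring order: cyclohexene first (step 3), oxane second (step 7). The bought carbinol centre sets C1' and C2, is then erased (step 5) and reset from C2 (step 6).

Assumption: one-pot telescoped operations (steps 2, 6, 7, 8) count as single steps; 1, 2, 4, 6 and all reagents are commercial. Locants are those of the target name (oxane C2, C3, C5, C6; cyclohexyl C1', C3', C4'). None of this has been run; selectivities are predictions from the stated models.

**Step 1**
Reactants: 1 methyl (2S)-oxirane-2-carboxylate; 2 (2-methylprop-1-en-1-yl)magnesium bromide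
Product: 3 methyl (2S)-2-hydroxy-5-methylhex-4-enoate
Conditions: 2 (1.3 equiv), CuI (10 mol %), THF, −40 °C; aq. NH4Cl
Reagents that add atoms: (2-methylprop-1-en-1-yl)magnesium bromide, CC(C)=C[Mg]Br
Why: Cu-catalysed SN2 opening of the epoxide at the unsubstituted CH2 (alkenyl cuprate) leaves the bought stereocentre untouched.

**Step 2**
Reactants: 3; 4 vinylmagnesium bromide
Product: 5 (4S)-4-hydroxy-7-methylocta-1,6-dien-3-one
Conditions: MeNH(OMe)·HCl, i-PrMgCl, THF, −20 °C; then 4, −20 → 0 °C; inverse quench into cold 1 M HCl
Reagents that add atoms: vinylmagnesium bromide, C=C[Mg]Br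
Why: One-pot Weinreb amide formation and Weinreb ketone synthesis; the magnesium alkoxide protects the α-centre from enolisation and the cold acidic quench prevents amine conjugate addition to the enone.

**Step 3**
Reactants: 5; 6 isoprene
Product: 7 (2S)-2-hydroxy-5-methyl-1-[(1S)-4-methylcyclohex-3-en-1-yl]hex-4-en-1-one
Conditions: ZnCl2 (1.1 equiv), isoprene (5 equiv), BHT, CH2Cl2, −40 → −20 °C
Reagents that add atoms: isoprene, CC(=C)C=C
Why: Diels–Alder of a chelated (O–H/Zn···O=C, s-cis) α'-hydroxy enone; isoprene adds "para" and to the face opposite the CH2–prenyl group of the carbinol carbon, setting C1' as S.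

**Step 4**
Reactants: 7
Product: 8 (2R,3S)-6-methyl-2-[(1S)-4-methylcyclohex-3-en-1-yl]hept-5-ene-2,3-diol
Conditions: MeMgBr (3 equiv), THF, −78 °C
Reagents that add atoms: methylmagnesium bromide, C[Mg]Br
Why: Cram-chelate Grignard addition; the five-membered Mg chelate of the α-alkoxide and ketone is attacked from the side of the carbinol H, setting C2 as R.

**Step 5**
Reactants: 8
Product: 9 (2R)-2-hydroxy-6-methyl-2-[(1S)-4-methylcyclohex-3-en-1-yl]hept-5-en-3-one
Conditions: SO3·pyridine, DMSO, i-Pr2NEt, CH2Cl2, 0 °C
Reagents that add atoms: none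
Why: Parikh–Doering oxidation removes only the secondary alcohol, which has the wrong configuration for the target (no glycol cleavage; the tertiary OH and both alkenes are inert).

**Step 6**
Reactants: 9
Product: 10 (2R,3R)-2-hydroxy-6-methyl-2-[(1S)-4-methylcyclohex-3-en-1-yl]hept-5-en-3-yl acetate
Conditions: TMSOTf, 2,6-lutidine, CH2Cl2, −78 °C; L-Selectride, THF, −78 °C; Ac2O, DMAP, −78 → 0 °C; citric acid, MeOH work-up
Reagents that add atoms: acetic anhydride, CC(=O)OC(C)=O
Why: Polar Felkin–Anh reduction of the transient O-TMS ketone (C–OSi anti to the hydride, which passes the methyl rather than the cyclohexenyl group) gives the 3R carbinol; it is acetylated cold in situ (before O→O silyl migration) to mask O3 for step 7, and the tertiary TMS ether falls off on acidic work-up.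

**Step 7**
Reactants: 10
Product: 12 (2R,3R,5R)-5-bromo-2,6,6-trimethyl-2-[(1S)-4-methylcyclohex-3-en-1-yl]oxan-3-ol, via acetate 11 (not isolated)
Conditions: undivided cell, graphite(+)/Pt(−), 5 mA cm⁻², 2.2 F mol⁻¹, Et4NBr (1.3 equiv, syringe pump), n-Bu4NPF6, HFIP/CH2Cl2 1:1, 0 °C; then evaporate, K2CO3, MeOH, rt
Reagents that add atoms: tetraethylammonium bromide, CC[N+](CC)(CC)CC.[Br-]
Why: Anodic bromide oxidation gives a bromonium ion that only the side-chain alkene can trap internally (6-endo, Markovnikov bromoetherification, favoured by HFIP); the chair transition state with cyclohexenyl equatorial, C2-methyl axial and Br equatorial sets C5 as R, and the acetate, which blocks 5-endo closure by O3, is then removed by methanolysis.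

**Step 8**
Reactants: 12
Product: 13 (2R,3R,5R)-5-bromo-2-[(1S,3R,4R)-4-bromo-3-chloro-4-methylcyclohexyl]-2,6,6-trimethyloxan-3-ol (trans-diaxial isomer of caespitol with the two ring halogens interchanged)
Conditions: PhSeCl (1.05 equiv), CH2Cl2, −78 °C; then Br2 (1.1 equiv), −78 → −40 °C
Reagents that add atoms: phenylselenenyl chloride, Cl[Se]c1ccccc1 (Cl retained); bromine, BrBr
Why: Proposed new method: a selenium-relayed, regio-reversed anti chlorobromination in which reversible seleniranium formation is followed by kinetic trans-diaxial (Fürst–Plattner) chloride attack at the less hindered C3' (possible only from the seleniranium cis to the C1' substituent, giving axial C3'–Cl and axial C4'–SePh), after which Br2 oxidises selenium to Se(IV) and the tertiary C–Se bond ionises with help from the antiperiplanar chlorine so that bromide returns with retention; the closest known reactions are kinetic anti-Markovnikov anti-addition of PhSeCl to alkenes, bromodeselenation of alkyl phenyl selenides and selenium-catalysed alkene dihalogenation.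

**Step 9**
Reactants: 13
Product: 14 caespitol, (2R,3R,5R)-5-bromo-2-[(1S,3S,4S)-3-bromo-4-chloro-4-methylcyclohexyl]-2,6,6-trimethyloxan-3-ol
Conditions: MeNO2, powdered K2CO3, 70 °C
Reagents that add atoms: none
Why: Diaxial → diequatorial (dyotropic) 1,2-interchange of vicinal halides: the axial tertiary Br bridges to C3' as the antiperiplanar Cl migrates to C4', inverting both centres to equatorial C3'–Br (cis to the C1' substituent) and equatorial C4'–Cl, i.e. 3'S,4'S.

**Compound list**
1 | methyl (2S)-oxirane-2-carboxylate | COC(=O)[C@@H]1CO1 | starting material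
2 | (2-methylprop-1-en-1-yl)magnesium bromide | CC(C)=C[Mg]Br | starting material
3 | methyl (2S)-2-hydroxy-5-methylhex-4-enoate | COC(=O)[C@@H](O)CC=C(C)C | intermediate
4 | vinylmagnesium bromide | C=C[Mg]Br | starting material
5 | (4S)-4-hydroxy-7-methylocta-1,6-dien-3-one | C=CC(=O)[C@@H](O)CC=C(C)C | intermediate
6 | isoprene | CC(=C)C=C | starting material
7 | (2S)-2-hydroxy-5-methyl-1-[(1S)-4-methylcyclohex-3-en-1-yl]hex-4-en-1-one | CC1=CC[C@H](CC1)C(=O)[C@@H](O)CC=C(C)C | intermediate
8 | (2R,3S)-6-methyl-2-[(1S)-4-methylcyclohex-3-en-1-yl]hept-5-ene-2,3-diol | CC1=CC[C@H](CC1)[C@@](C)(O)[C@@H](O)CC=C(C)C | intermediate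
9 | (2R)-2-hydroxy-6-methyl-2-[(1S)-4-methylcyclohex-3-en-1-yl]hept-5-en-3-one | CC1=CC[C@H](CC1)[C@@](C)(O)C(=O)CC=C(C)C | intermediate
10 | (2R,3R)-2-hydroxy-6-methyl-2-[(1S)-4-methylcyclohex-3-en-1-yl]hept-5-en-3-yl acetate | CC1=CC[C@H](CC1)[C@@](C)(O)[C@H](OC(C)=O)CC=C(C)C | intermediate
11 | (2R,3R,5R)-5-bromo-2,6,6-trimethyl-2-[(1S)-4-methylcyclohex-3-en-1-yl]oxan-3-yl acetate | CC1(C)O[C@](C)([C@H]2CCC(C)=CC2)[C@H](OC(C)=O)C[C@H]1Br | intermediate (not isolated)
12 | (2R,3R,5R)-5-bromo-2,6,6-trimethyl-2-[(1S)-4-methylcyclohex-3-en-1-yl]oxan-3-ol | CC1(C)O[C@](C)([C@H]2CCC(C)=CC2)[C@H](O)C[C@H]1Br | intermediate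
13 | (2R,3R,5R)-5-bromo-2-[(1S,3R,4R)-4-bromo-3-chloro-4-methylcyclohexyl]-2,6,6-trimethyloxan-3-ol | CC1(C)O[C@](C)([C@H]2CC[C@@](C)(Br)[C@H](Cl)C2)[C@H](O)C[C@H]1Br | intermediate
14 | caespitol | CC1(C)O[C@](C)([C@H]2CC[C@](C)(Cl)[C@@H](Br)C2)[C@H](O)C[C@H]1Br | target

**Totals**
Total steps: 9. Longest linear sequence: 9 (fully linear from 1).

**Three steps most likely to fail**
1. Step 8 (proposed new step). The risks are incomplete kinetic anti-Markovnikov selectivity of the PhSeCl addition and retro-selenenylation or E1 loss on bromination. Fallback (known chemistry, stereospecific):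
   - NBS in aqueous acetone gives the trans-diaxial bromohydrin.
   - NaOH closes it to the epoxide cis to the C1' substituent.
   - Li2CuCl4 opens the epoxide at C3' with inversion (Fürst–Plattner).
   - HBr in CH2Cl2 at −40 °C converts the tertiary alcohol to the bromide with retention (neighbouring Cl), giving 13.
2. Step 9. The risks are that the diaxial/diequatorial equilibrium may not lie far enough toward 14 (my estimate is that it could be close to 1:1) and that the tertiary bromide may eliminate. Fallback under kinetic control, starting from the PhSeCl adduct of 12: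
   - H2O2 selenoxide elimination gives the axial allylic chloride (3'-chloro-4'-methylidene).
   - LiBr displaces the chloride by SN2 with inversion, giving the equatorial C3'–Br.
   - Markovnikov HCl addition, with chloride delivered anti to the bridging bromine, gives 14 without passing through 13.
3. Step 7. The risks are competing 5-exo closure to the oxolane and dibromination of the ring alkene by anodically generated Br2. Fallback: replace the electrolysis with a stoichiometric bromonium reagent (TBCO in MeNO2 or NBS in HFIP) on 10, and convert any 5-exo tertiary bromide to the oxane by Ag(I)-promoted ring expansion through the oxiranium ion.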